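Remark on numbering: carbon atoms carry labdane numbers (decalin C1–C10, chain C11–C15, C16 the methyl on C13, C17 the methyl on C8, C18 the equatorial and C19 the axial carbon on C4, C20 the methyl on C10). Labdane-type names below use that skeleton for numbering only, and the CIP descriptors written in front are the actual ones (ent series: 4S,5S,8S,9S,10R).

## Analysis of the target

Target 24 is an ent-labdane: a trans-fused decalin (rings A and B) with a five-carbon chain on C9 that ends in a C15 hydrogen malonate, and no further ring. Five of its six stereocentres lie on the decalin (C4, C5, C8, C9, C10). H5 and H9 are on one face and the three methyl groups C19, C20 and C17 are axial on the other. The C18 hydroxymethyl, the C8 hydroxyl and the C9 chain are equatorial, so the C8–O bond is anti to the C9–C10 bond. The sixth stereocentre, C13 (S), sits four bonds from the nearest ring stereocentre and cannot be set by the ring. The sensitive groups are the tertiary C8 alcohol (ionises and dehydrates in acid), the malonic half ester (acidic methylene, decarboxylation on heating) and two primary hydroxyls, C15 and the neopentyl C18, of which only C15 is acylated. The difficulty lies in the two quaternary carbons C4 and C10 in a 1,3-relationship, in C4 being a stereocentre that differs only by CH3 against CH2OH, and in the tertiary carbinol C8 next to C9, all in one absolute sense. The strategy rests on one feature: C3 is a plain CH2, C4 carries CH3 and CH2OH, and the C8 oxygen is anti to C9–C10. This is what remains when an oxirane spanning C4 and C18 opens at C4, the alkenes C5=C10 and C8=C9 add in a chair–chair fold, and an oxygen ends the cascade at C8. If that oxygen belongs to a C13 methyl ketone, the cascade also stores C13 for the side chain.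

## Retrosynthetic reasoning

The C15–O acyl bond is cut first. The malonic half ester is the least robust group of 24 and the only thing that distinguishes C15 from C18, so it is put on last, from diol 21 and benzyl hydrogen malonate 22 by way of the mixed malonate 23. Keeping the C18 oxygen as a benzyl ether lets one hydrogenolysis free C18–OH and the acid together. The forward steps must acylate the primary C15–OH beside the tertiary C8–OH and then remove both benzyl groups without acid, base or heat.

C13 is traced back across C13=C14: 21 comes from the (E)-allylic alcohol 20. Substrate control is not available at this distance, and an allylic hydroxyl is the best handle for a ligand-controlled hydrogenation. Forward, the catalyst must choose one face of a geometrically pure alkene.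

The C13=C14 bond is cut to methyl ketone 16 and phosphonate 17 through enoate 19. The cut is made here because C13 then is a carbonyl carbon and C14–C15 come from a two-carbon reagent. The olefination must give the (E)-ester and the reduction to 20 must be a 1,2-reduction.

Ketone 16 is a delta-hydroxy ketone, the hydrate of a six-membered cyclic enol ether. Closing the C13–O–C8 ring in thought leads to benzyl ether 15 and its alcohol 14. The gain is that C8–O, C9 and C13 become part of a ring that a cyclization can form, and the enol ether shields the tertiary alcohol while C18 is benzylated.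

The key disconnection cuts C4–C5, C9–C10 and C8–O of 14 together and gives the acyclic epoxy dienone 13. Each of these bonds is an anti-addition bond of a cation–alkene cascade: C5=C10 and C8=C9 become (E)-alkenes, C4 with C18 becomes a 2,2-disubstituted oxirane, and the ring oxygen becomes a ketone. Three rings and five stereocentres are exchanged for one stereocentre and two alkene geometries. Forward, the cascade must open the oxirane at C4 with inversion, fold chair–chair with C18 equatorial, and end at oxygen.

The oxirane C18–O bond is cut to the 1,2-diol of keto diol 11 (through its primary tosylate 12), since closure by the tertiary oxygen onto C18 leaves the stereocentre untouched. Ketone and diol are masked together as ketal–acetonide 10 so that an organometallic coupling can build the chain.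

The C1–C2 bond is cut next. C1 is allylic and can be the electrophile of a copper-catalysed coupling that keeps the (E)-alkene. The cut also separates the terpene part from the part that holds the only stereocentre: allylic bromide 4 and bromide 8, the latter used as Grignard reagent 9. A cut nearer to the quaternary carbon would be hindered, and a cut at C2–C3 would give fragments that are harder to obtain.

Bromide 4 goes back through allylic alcohol 3 and ketal 2 to geranylacetone 1. The C1 oxygen is placed by allylic oxidation of the terminal (E)-methyl group, and the C8=C9 geometry is bought.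

Bromide 8 goes back through acetonide alcohol 7 and triol 6 to (S)-citramalic acid 5. Its tertiary carbinol carbon is C4 with C19 attached, and only reductions and functional-group exchange away from the stereocentre are needed.

## Alternatives that were turned down

Alternative 1: The cut is made in ring B at C9–C11 and C10–C20. The achiral 4-silyloxy-4-methylcyclohexadienone A1 would receive the whole C11–C15 chain from the dialkylzinc A2 and a methyl group at C10.
- Forward key step: a copper catalyst with a chiral phosphoramidite ligand adds the alkyl group of A2 to one of the two enantiotopic enone arms of A1, anti to the silyloxy group, and the zinc enolate is methylated to give cyclohexenone A3.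
- For: C8 and C9 come from one catalyst-controlled event on a flat, cheap ring. C13 is brought in ready-made inside A2, so the E/Z and hydrogenation questions of steps 13 to 15 do not arise. On C13 this alternative is the stronger one.
- Against: A3 holds ring B only. C10 is still a CH and must be alkylated again to become quaternary. Ring A, with the C4 stereocentre, the C18 oxygen and the trans C5–H, has to be annulated stepwise, and the C5 carbonyl and the C6=C7 alkene must be removed afterwards. A3 is also a gamma-silyloxy enone, which can lose silanol and aromatise under the enolising conditions that any annulation needs.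
- Comparison: the chosen route forms both carbocycles, three skeletal bonds and five stereocentres in step 10 and needs seven steps after it; here well over ten would follow the key step.

Alternative 2: Rings A and B are cut together at C5–C10 and C8–C9, with a C6=C7 cyclohexene as retron. The acyclic trienal A4 carries an (E)-enal as dienophile and an (E,E)-1-silyloxydiene.
- Forward key step: an alkylaluminium chloride activates the aldehyde and the intramolecular Diels–Alder reaction gives octalin A5.
- For: two rings and four stereocentres arise in one pericyclic step whose geometry is easier to predict than a cation cascade, and C11 arrives as an aldehyde for chain extension.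
- Against: the C4 quaternary stereocentre must already be present, enantiomerically pure, in A4. It is the only element that can direct the diene face, and it must do so through the same CH3 against CH2O discrimination that limits step 10, so nothing is gained there. The dienophile is beta,beta-disubstituted and has to create the quaternary C10, which slows the cycloaddition. C8 arrives as a secondary ether; oxidation and methyl addition would have to bring the methyl group in axially, syn to C20, against the normal equatorial approach. The C6=C7 alkene, an aldehyde next to an epimerisable C9, and C13 all remain.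
- Comparison: the chosen cascade sets the C8 carbinol directly by anti addition and ends closer to 24.

Alternative 3: Only C9–C10 is cut, and ring A is taken from an arene. Phenol A6 carries a tether with an (8S,9S)-oxirane.
- Forward key step: a potassium alkoxide base lets the para carbon of the phenolate open the oxirane at the secondary C9, which closes ring B and gives dienone A7.
- For: the step is an SN2 opening, so C8 (retention) and C9 (inversion) follow stereospecifically from an oxirane that can be made by reagent-controlled epoxidation of an (E)-alkene. C13 again comes in with the chain. On the certainty of C8, C9 and C13 this alternative is stronger than the chosen route, where these centres depend on folding and on a later hydrogenation.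
- Against: the attacking para carbon already bears the C20 methyl, so the new bond creates a quaternary centre at a hindered site and competes with 5-exo opening at the tertiary C8 and with ortho attack. A7 still lacks what is difficult in ring A: the C4 quaternary stereocentre with its C18 oxygen and the trans C5–H. The C3 carbonyl and the C1=C2 alkene must also be removed. This would take some eight to ten further steps, with the C4 alkylation again facing the axial C20 methyl.
- Comparison: the chosen route pays with a less secure fold, but it delivers ring A, C4 and C18 in the same step and reaches 24 in fewer steps.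

Key step: step 10

## Steps

Step 1
Reactants: 1 (E)-geranylacetone [(5E)-6,10-dimethylundeca-5,9-dien-2-one]
Product: 2 2-[(3E)-4,8-dimethylnona-3,7-dien-1-yl]-2-methyl-1,3-dioxolane
Conditions: HOCH2CH2OH, PPTS (cat.), benzene, reflux, Dean–Stark
Reagents that add atoms: ethylene glycol, OCCO
Why: Acid-catalysed ketalisation with azeotropic removal of water masks the methyl ketone against the Grignard reagent of step 7; the weak pyridinium acid leaves the trisubstituted alkenes alone.

Step 2
Reactants: 2 2-[(3E)-4,8-dimethylnona-3,7-dien-1-yl]-2-methyl-1,3-dioxolane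
Product: 3 (2E,6E)-2,6-dimethyl-9-(2-methyl-1,3-dioxolan-2-yl)nona-2,6-dien-1-ol
Conditions: SeO2 (cat.), t-BuOOH (anhydrous, in decane), CH2Cl2, 0 °C → rt
Reagents that add atoms: tert-butyl hydroperoxide, CC(C)(C)OO
Why: SeO2-catalysed allylic hydroxylation (ene reaction, then 2,3-sigmatropic shift) attacks the (E)-methyl group of the terminal, least hindered trisubstituted alkene and so gives the (E)-allylic alcohol; the reaction is stopped before full conversion because the internal alkene and over-oxidation compete.

Step 3
Reactants: 3 (2E,6E)-2,6-dimethyl-9-(2-methyl-1,3-dioxolan-2-yl)nona-2,6-dien-1-ol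
Product: 4 2-[(3E,7E)-9-bromo-4,8-dimethylnona-3,7-dien-1-yl]-2-methyl-1,3-dioxolane
Conditions: CBr4, PPh3, CH2Cl2, 0 °C
Reagents that add atoms: carbon tetrabromide, BrC(Br)(Br)Br
Why: Appel bromination converts the primary allylic alcohol under neutral conditions, so the ketal survives and the alkene neither migrates nor isomerises; 4 is used at once.

Step 4
Reactants: 5 (S)-citramalic acid [(2S)-2-hydroxy-2-methylbutanedioic acid]
Product: 6 (2S)-2-methylbutane-1,2,4-triol
Conditions: BH3·SMe2, B(OMe)3, THF, 0 °C → rt; then CH3OH
Reagents that add atoms: none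
Why: Borane reduces both carboxyl groups without touching the tertiary carbinol carbon, so the stereocentre is carried over unchanged; methanol work-up removes boron as volatile B(OMe)3, which suits a water-soluble triol.

Step 5
Reactants: 6 (2S)-2-methylbutane-1,2,4-triol
Product: 7 2-[(4S)-2,2,4-trimethyl-1,3-dioxolan-4-yl]ethan-1-ol
Conditions: (CH3)2C(OCH3)2, acetone, p-TsOH (cat.), rt; Et3N
Reagents that add atoms: 2,2-dimethoxypropane, COC(C)(C)OC
Why: Acetonide formation under thermodynamic control favours the five-membered dioxolane across the 1,2-diol over the six-membered ring, which would hold an axial methyl group; the primary C-4 hydroxyl stays free.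

Step 6
Reactants: 7 2-[(4S)-2,2,4-trimethyl-1,3-dioxolan-4-yl]ethan-1-ol
Product: 8 (4S)-4-(2-bromoethyl)-2,2,4-trimethyl-1,3-dioxolane
Conditions: CBr4, PPh3, Et3N (0.2 equiv), CH2Cl2, 0 °C → rt
Reagents that add atoms: carbon tetrabromide, BrC(Br)(Br)Br
Why: Appel bromination of the primary alcohol; the buffered neutral medium keeps the acetonide intact.

Step 7
Reactants: 8 (4S)-4-(2-bromoethyl)-2,2,4-trimethyl-1,3-dioxolane; 4 2-[(3E,7E)-9-bromo-4,8-dimethylnona-3,7-dien-1-yl]-2-methyl-1,3-dioxolane
Product: 10 (4S)-4-[(4E,8E)-4,8-dimethyl-11-(2-methyl-1,3-dioxolan-2-yl)undeca-4,8-dien-1-yl]-2,2,4-trimethyl-1,3-dioxolane, via Grignard reagent 9 (not isolated)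
Conditions: 8, Mg, THF, 35 °C; then 4, Li2CuCl4 (3 mol%), THF, −30 → 0 °C
Reagents that add atoms: none
Why: Li2CuCl4 in THF directs alkyl Grignard reagents to the alpha carbon of a primary allylic bromide (SN2) with retention of the (E)-alkene, which forms the C1–C2 bond; the gamma-alkoxy Grignard reagent 9 is stable at this temperature and the ketal and acetonide are inert.

Step 8
Reactants: 10 (4S)-4-[(4E,8E)-4,8-dimethyl-11-(2-methyl-1,3-dioxolan-2-yl)undeca-4,8-dien-1-yl]-2,2,4-trimethyl-1,3-dioxolane
Product: 11 (5E,9E,14S)-14,15-dihydroxy-6,10,14-trimethylpentadeca-5,9-dien-2-one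
Conditions: 1 M HCl, THF, rt
Reagents that add atoms: water, O
Why: Aqueous acid hydrolyses the ketal and the acetonide together; dilute acid at room temperature does not protonate the trisubstituted alkenes.

Step 9
Reactants: 11 (5E,9E,14S)-14,15-dihydroxy-6,10,14-trimethylpentadeca-5,9-dien-2-one
Product: 13 (5E,9E)-6,10-dimethyl-13-[(2S)-2-methyloxiran-2-yl]trideca-5,9-dien-2-one, via primary tosylate 12 (not isolated)
Conditions: TsCl, pyridine, CH2Cl2, 0 °C → rt; then K2CO3, CH3OH, rt
Reagents that add atoms: none
Why: The primary hydroxyl is sulfonylated selectively beside the tertiary one and the tertiary alkoxide then displaces the tosylate (intramolecular Williamson closure); no bond to the stereocentre is broken, so the configuration of 5 is retained in the (S)-oxirane.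

Step 10
Reactants: 13 (5E,9E)-6,10-dimethyl-13-[(2S)-2-methyloxiran-2-yl]trideca-5,9-dien-2-one
Product: 14 (4S,5S,8S,9S,10R)-8,13-epoxy-14,15-dinorlabd-12-en-18-ol (tricyclic enol ether with free, equatorial C18 hydroxymethyl)
Conditions: CH3AlCl2 (1.1 equiv, slow addition), CH2Cl2, −78 °C; Et3N, then aq. NaHCO3
Reagents that add atoms: none
Why: CH3AlCl2 binds the oxirane oxygen and weakens the C4–O bond; C5 of the C5=C10 alkene attacks C4 from the side opposite the leaving oxygen, C9 of the C8=C9 alkene attacks the C10 cation, the ketone oxygen adds to the C8 cation, and the oxocarbenium ion loses a C12 proton, which the Al–CH3 bond removes as methane. The closest known reaction type is the Lewis-acid epoxide-initiated polyene cyclization ended by a carbonyl oxygen, the mode by which acyclic terpenyl acetones give cyclic enol ethers. Ring A closes 6-endo at the C5=C10 alkene (bond C4–C5), ring B 6-endo at the C8=C9 alkene (bond C9–C10), and the pyran ring by O–C8 bond formation, which is again 6-endo with respect to the former C8=C9 alkene and leaves C13=O inside the ring. C4 is set by inversion of the (S)-oxirane. C5 and C10 follow from anti addition across the (E)-C5=C10 alkene in a chair, and C9 and C8 from anti addition across the (E)-C8=C9 alkene in the second chair, which puts H5 and H9 on the face opposite C20 and the C8–O bond equatorial, anti to C9–C10. The step needs the ring A chair in which the C18–O–Al arm is equatorial and C19 axial, because this choice decides whether the fixed (4S) centre is joined to the wanted ring system or to its mirror-image ring system with C18 axial. Only the size of the aluminium-bearing arm against that of a methyl group speaks for this chair, so two separable diastereomers must be expected and the preference is not secure. Slow addition of about one equivalent of CH3AlCl2 leaves most ketone oxygen uncomplexed, so that capture at C8 can outrun proton loss from the C8 cation.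

Step 11
Reactants: 14 (4S,5S,8S,9S,10R)-8,13-epoxy-14,15-dinorlabd-12-en-18-ol
Product: 15 (4S,5S,8S,9S,10R)-18-(benzyloxy)-8,13-epoxy-14,15-dinorlabd-12-ene
Conditions: NaH, BnBr, Bu4NI (cat.), THF/DMF, 0 °C → rt
Reagents that add atoms: benzyl bromide, BrCc1ccccc1
Why: Williamson etherification of the neopentyl C18 alkoxide; strongly basic conditions are the ones the acid-labile enol ether tolerates, and the benzyl group later falls together with the benzyl ester.

Step 12
Reactants: 15 (4S,5S,8S,9S,10R)-18-(benzyloxy)-8,13-epoxy-14,15-dinorlabd-12-ene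
Product: 16 (4S,5S,8S,9S,10R)-18-(benzyloxy)-8-hydroxy-14,15-dinorlabdan-13-one
Conditions: 0.5 M HCl, THF, 0 °C → rt; NaHCO3 before concentration
Reagents that add atoms: water, O
Why: Acid-catalysed hydration of the enol ether (protonation at C12, water addition at C13, opening of the hemiketal) frees the C13 methyl ketone and the C8 tertiary alcohol without touching a stereocentre; the product is kept free of acid on isolation so that it does not dehydrate back.

Step 13
Reactants: 16 (4S,5S,8S,9S,10R)-18-(benzyloxy)-8-hydroxy-14,15-dinorlabdan-13-one; 17 triethyl phosphonoacetate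
Product: 19 ethyl (4S,5S,8S,9S,10R,13E)-18-(benzyloxy)-8-hydroxylabd-13-en-15-oate, via sodium phosphonate 18 (not isolated)
Conditions: 17 (3 equiv), NaH (2.7 equiv), THF, 0 °C; then 16, rt → 50 °C
Reagents that add atoms: none
Why: Horner–Wadsworth–Emmons olefination of the methyl ketone forms C13=C14; the (E)-ester, with the ester trans to the larger C12 chain, should predominate and the minor (Z)-isomer is removed by chromatography. Phosphonate is kept in excess over NaH so that no free base generates the C8 alkoxide.

Step 14
Reactants: 19 ethyl (4S,5S,8S,9S,10R,13E)-18-(benzyloxy)-8-hydroxylabd-13-en-15-oate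
Product: 20 (4S,5S,8S,9S,10R,13E)-18-(benzyloxy)labd-13-ene-8,15-diol
Conditions: (i-Bu)2AlH (3.5 equiv), CH2Cl2, −78 → −20 °C; aq. potassium sodium tartrate
Reagents that add atoms: none
Why: (i-Bu)2AlH reduces the conjugated ester in 1,2-fashion to the allylic alcohol and leaves the alkene geometry alone; one extra equivalent is consumed by the tertiary hydroxyl.

Step 15
Reactants: 20 (4S,5S,8S,9S,10R,13E)-18-(benzyloxy)labd-13-ene-8,15-diol
Product: 21 (4S,5S,8S,9S,10R,13S)-18-(benzyloxy)labdane-8,15-diol
Conditions: H2 (50 atm), Ru(OAc)2[(R)-BINAP] (1 mol%), CH3OH, rt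
Reagents that add atoms: none
Why: BINAP–ruthenium dicarboxylate hydrogenation of an allylic alcohol: the hydroxyl binds ruthenium and the (R)-ligand delivers hydrogen to the face of the (E)-alkene that gives 13S, the same sense as geraniol to (S)-citronellol. The benzyl ether and the remote tertiary alcohol do not interfere.

Step 16
Reactants: 21 (4S,5S,8S,9S,10R,13S)-18-(benzyloxy)labdane-8,15-diol; 22 benzyl hydrogen malonate [3-(benzyloxy)-3-oxopropanoic acid]
Product: 23 benzyl (4S,5S,8S,9S,10R,13S)-18-(benzyloxy)-8-hydroxylabdan-15-yl propanedioate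
Conditions: 22 (1.1 equiv), DCC (1.1 equiv), DMAP (5 mol%), CH2Cl2, 0 °C
Reagents that add atoms: none
Why: Steglich esterification; the unhindered primary C15 hydroxyl is acylated at 0 °C while the tertiary C8 hydroxyl is too hindered to react with one equivalent of the acid.

Step 17
Reactants: 23 benzyl (4S,5S,8S,9S,10R,13S)-18-(benzyloxy)-8-hydroxylabdan-15-yl propanedioate
Product: 24 3-{[(3S)-5-[(1S,2S,4aS,5S,8aR)-2-hydroxy-5-(hydroxymethyl)-2,5,8a-trimethyldecahydronaphthalen-1-yl]-3-methylpentyl]oxy}-3-oxopropanoic acid (target)
Conditions: H2 (1 atm), Pd/C (10%), EtOAc, rt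
Reagents that add atoms: none
Why: Hydrogenolysis cleaves the benzyl ester and the benzyl ether in one neutral operation, so neither the tertiary alcohol nor the malonic half ester meets acid, base or heat.

## Compound list

1 | (E)-geranylacetone, (5E)-6,10-dimethylundeca-5,9-dien-2-one | CC(=O)CC/C=C(\C)CCC=C(C)C | starting material
2 | 2-[(3E)-4,8-dimethylnona-3,7-dien-1-yl]-2-methyl-1,3-dioxolane | CC1(CC/C=C(\C)CCC=C(C)C)OCCO1 | intermediate
3 | (2E,6E)-2,6-dimethyl-9-(2-methyl-1,3-dioxolan-2-yl)nona-2,6-dien-1-ol | CC1(CC/C=C(\C)CC/C=C(\C)CO)OCCO1 | intermediate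
4 | 2-[(3E,7E)-9-bromo-4,8-dimethylnona-3,7-dien-1-yl]-2-methyl-1,3-dioxolane | CC1(CC/C=C(\C)CC/C=C(\C)CBr)OCCO1 | intermediate
5 | (S)-citramalic acid, (2S)-2-hydroxy-2-methylbutanedioic acid | C[C@](O)(CC(=O)O)C(=O)O | starting material
6 | (2S)-2-methylbutane-1,2,4-triol | C[C@](O)(CCO)CO | intermediate
7 | 2-[(4S)-2,2,4-trimethyl-1,3-dioxolan-4-yl]ethan-1-ol | C[C@]1(CCO)COC(C)(C)O1 | intermediate
8 | (4S)-4-(2-bromoethyl)-2,2,4-trimethyl-1,3-dioxolane | C[C@]1(CCBr)COC(C)(C)O1 | intermediate
9 | {2-[(4S)-2,2,4-trimethyl-1,3-dioxolan-4-yl]ethyl}magnesium bromide (Grignard reagent, formed in the flask) | C[C@]1(CC[Mg]Br)COC(C)(C)O1 | intermediate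
10 | (4S)-4-[(4E,8E)-4,8-dimethyl-11-(2-methyl-1,3-dioxolan-2-yl)undeca-4,8-dien-1-yl]-2,2,4-trimethyl-1,3-dioxolane | CC1(CC/C=C(\C)CC/C=C(\C)CCC[C@@]2(C)COC(C)(C)O2)OCCO1 | intermediate
11 | (5E,9E,14S)-14,15-dihydroxy-6,10,14-trimethylpentadeca-5,9-dien-2-one | CC(=O)CC/C=C(\C)CC/C=C(\C)CCC[C@](C)(O)CO | intermediate
12 | (2S,6E,10E)-2-hydroxy-2,6,10-trimethyl-14-oxopentadeca-6,10-dien-1-yl 4-methylbenzenesulfonate (primary tosylate, formed in the flask) | CC(=O)CC/C=C(\C)CC/C=C(\C)CCC[C@](C)(O)COS(=O)(=O)c1ccc(C)cc1 | intermediate
13 | (5E,9E)-6,10-dimethyl-13-[(2S)-2-methyloxiran-2-yl]trideca-5,9-dien-2-one | CC(=O)CC/C=C(\C)CC/C=C(\C)CCC[C@@]1(C)CO1 | intermediate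
14 | (4S,5S,8S,9S,10R)-8,13-epoxy-14,15-dinorlabd-12-en-18-ol | CC1=CC[C@H]2[C@]3(C)CCC[C@](C)(CO)[C@H]3CC[C@]2(C)O1 | intermediate
15 | (4S,5S,8S,9S,10R)-18-(benzyloxy)-8,13-epoxy-14,15-dinorlabd-12-ene | CC1=CC[C@H]2[C@]3(C)CCC[C@](C)(COCc4ccccc4)[C@H]3CC[C@]2(C)O1 | intermediate
16 | (4S,5S,8S,9S,10R)-18-(benzyloxy)-8-hydroxy-14,15-dinorlabdan-13-one | CC(=O)CC[C@H]1[C@]2(C)CCC[C@](C)(COCc3ccccc3)[C@H]2CC[C@]1(C)O | intermediate
17 | triethyl phosphonoacetate | CCOC(=O)CP(=O)(OCC)OCC | starting material
18 | sodium (diethoxyphosphoryl)(ethoxycarbonyl)methanide (sodium phosphonate, formed in the flask) | [Na+].CCOC(=O)[CH-]P(=O)(OCC)OCC | intermediate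
19 | ethyl (4S,5S,8S,9S,10R,13E)-18-(benzyloxy)-8-hydroxylabd-13-en-15-oate | CCOC(=O)/C=C(\C)CC[C@H]1[C@]2(C)CCC[C@](C)(COCc3ccccc3)[C@H]2CC[C@]1(C)O | intermediate
20 | (4S,5S,8S,9S,10R,13E)-18-(benzyloxy)labd-13-ene-8,15-diol | OC/C=C(\C)CC[C@H]1[C@]2(C)CCC[C@](C)(COCc3ccccc3)[C@H]2CC[C@]1(C)O | intermediate
21 | (4S,5S,8S,9S,10R,13S)-18-(benzyloxy)labdane-8,15-diol | C[C@H](CCO)CC[C@H]1[C@]2(C)CCC[C@](C)(COCc3ccccc3)[C@H]2CC[C@]1(C)O | intermediate
22 | benzyl hydrogen malonate, 3-(benzyloxy)-3-oxopropanoic acid | OC(=O)CC(=O)OCc1ccccc1 | starting material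
23 | benzyl (4S,5S,8S,9S,10R,13S)-18-(benzyloxy)-8-hydroxylabdan-15-yl propanedioate | C[C@H](CCOC(=O)CC(=O)OCc1ccccc1)CC[C@H]2[C@]3(C)CCC[C@](C)(COCc4ccccc4)[C@H]3CC[C@]2(C)O | intermediate
24 | 3-{[(3S)-5-[(1S,2S,4aS,5S,8aR)-2-hydroxy-5-(hydroxymethyl)-2,5,8a-trimethyldecahydronaphthalen-1-yl]-3-methylpentyl]oxy}-3-oxopropanoic acid | C[C@H](CCOC(=O)CC(=O)O)CC[C@H]1[C@]2(C)CCC[C@](C)(CO)[C@H]2CC[C@]1(C)O | target

## Step count and least certain steps

Total: 17 steps. Longest linear sequence: 14 steps (steps 1–3 or 4–6, then 7–17).

**Step 10 (key step).** The most likely failure is poor or reversed facial selection in the closure of ring A. The chair with the C18–O–Al arm equatorial is favoured only by the bulk of that arm, while the C18 carbon, tied back toward the leaving oxygen, is small at the moment of bond formation. The other chair gives the diastereomer in which the (4S) centre is joined to the mirror-image ring system with C18 axial. Two lesser drains are a hydride shift in the activated 2,2-disubstituted oxirane (Meinwald rearrangement to an aldehyde) and proton loss from the C8 cation before oxygen capture.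

Fallback: it sets out from bromide 4 and comes back at benzyl ether 15. It moves the initiating oxirane into ring A (C3–C4). For this ring-embedded oxirane the chair with the C3–O bond equatorial is the established course, and C4 follows stereospecifically from an (E)-alkene. Bromide 4 is alkylated with lithiated acetonitrile (LDA, CH3CN, THF, −78 °C) to give the nitrile F1, which (i-Bu)2AlH and mild hydrolysis convert into the aldehyde F2. Wittig reaction with ethyl 2-(triphenylphosphoranylidene)propanoate gives the (E)-enoate F3, and (i-Bu)2AlH the (E)-allylic alcohol F4. Sharpless asymmetric epoxidation (Ti(OiPr)4, D-(−)-diethyl tartrate, t-BuOOH, CH2Cl2, −20 °C) gives the (2R,3R)-epoxy alcohol F5. This is benzylated (NaH, BnBr) to the benzyl ether F6 and freed from the ketal (PPTS, wet acetone) to give the epoxy ketone F7. CH3AlCl2 in CH2Cl2 at −78 °C opens the oxirane at C4 and should give the tricyclic 3-hydroxy enol ether F8, with C3–OH and C18 both equatorial. Its xanthate F9 (NaH, CS2, CH3I) is reduced with Bu3SnH and AIBN in toluene (Barton–McCombie deoxygenation) to 15. Steps 4 to 9 fall away; the passage from 4 to 15 takes ten steps in place of five.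

**Step 7.** Formation of the gamma-alkoxy Grignard reagent may be eroded by Wurtz coupling and 1,3-elimination. The copper reagent may also attack the gamma carbon C5 of the allylic bromide (SN2′), which would give a branched isomer with a 1,1-disubstituted alkene.

Fallback: it sets out from 8 and 4 and comes back at 10. Bromide 8 is converted with PhSO2Na in DMF into the sulfone F10. Its lithium anion (n-BuLi, THF, −78 °C) is alkylated with 4, which can only react at the primary carbon of a non-allylic carbanion, to give the homoallylic sulfone F11 (both epimers at the sulfonyl carbon). Sodium amalgam, Na(Hg), with Na2HPO4 in CH3OH at −20 °C then removes the sulfonyl group to give 10.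

**Step 13.** The ketone rests partly as its cyclic hemiketal and may react slowly. The C8 alkoxide may close back onto the new enoate by conjugate addition, and E selectivity on a methyl ketone is incomplete.

Fallback: it sets out from 16 and comes back at 19. Ketone 16 is silylated at the tertiary hydroxyl with N-(trimethylsilyl)imidazole to give the trimethylsilyl ether F12, which can neither form a hemiketal nor add to an enoate. Olefination as in step 13 gives the silylated (E)-enoate F13, and dilute HCl in THF at 0 °C removes the silyl group to give 19.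

**Step 15.** Incomplete facial selectivity, or hydrogenation of residual (Z)-alcohol, would give the C13 epimer. As a remote diastereomer it would be hard to remove.

Fallback: it sets out from 19 and comes back at 21. Copper hydride conjugate reduction of the enoate (Cu(OAc)2, a chiral bisphosphine such as p-tol-BINAP, polymethylhydrosiloxane, t-BuOH, toluene) gives the saturated ester F14. The ligand enantiomer that delivers hydride to the face giving 13S is not assigned here and must first be fixed on a simple (E)-3-methylalk-2-enoate. LiAlH4 in THF then reduces F14 to 21.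

## Further compounds

F1 | step 10 | (4E,8E)-4,8-dimethyl-11-(2-methyl-1,3-dioxolan-2-yl)undeca-4,8-dienenitrile | CC1(CC/C=C(\C)CC/C=C(\C)CCC#N)OCCO1
F2 | step 10 | (4E,8E)-4,8-dimethyl-11-(2-methyl-1,3-dioxolan-2-yl)undeca-4,8-dienal | CC1(CC/C=C(\C)CC/C=C(\C)CCC=O)OCCO1
F3 | step 10 | ethyl (2E,6E,10E)-2,6,10-trimethyl-13-(2-methyl-1,3-dioxolan-2-yl)trideca-2,6,10-trienoate | CC1(CC/C=C(\C)CC/C=C(\C)CC/C=C(\C)C(=O)OCC)OCCO1
F4 | step 10 | (2E,6E,10E)-2,6,10-trimethyl-13-(2-methyl-1,3-dioxolan-2-yl)trideca-2,6,10-trien-1-ol | CC1(CC/C=C(\C)CC/C=C(\C)CC/C=C(\C)CO)OCCO1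
F5 | step 10 | [(2R,3R)-3-[(3E,7E)-3,7-dimethyl-10-(2-methyl-1,3-dioxolan-2-yl)deca-3,7-dien-1-yl]-2-methyloxiran-2-yl]methanol | CC1(CC/C=C(\C)CC/C=C(\C)CC[C@H]2O[C@]2(C)CO)OCCO1
F6 | step 10 | 2-[(3E,7E)-10-[(2R,3R)-3-[(benzyloxy)methyl]-3-methyloxiran-2-yl]-4,8-dimethyldeca-3,7-dien-1-yl]-2-methyl-1,3-dioxolane | CC1(CC/C=C(\C)CC/C=C(\C)CC[C@H]2O[C@]2(C)COCc3ccccc3)OCCO1
F7 | step 10 | (5E,9E)-12-[(2R,3R)-3-[(benzyloxy)methyl]-3-methyloxiran-2-yl]-6,10-dimethyldodeca-5,9-dien-2-one | CC(=O)CC/C=C(\C)CC/C=C(\C)CC[C@H]1O[C@]1(C)COCc2ccccc2
F8 | step 10 | (3R,4S,5S,8S,9S,10R)-18-(benzyloxy)-8,13-epoxy-14,15-dinorlabd-12-en-3-ol | CC1=CC[C@H]2[C@]3(C)CC[C@@H](O)[C@](C)(COCc4ccccc4)[C@H]3CC[C@]2(C)O1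
F9 | step 10 | O-[(3R,4S,5S,8S,9S,10R)-18-(benzyloxy)-8,13-epoxy-14,15-dinorlabd-12-en-3-yl] S-methyl carbonodithioate | CC1=CC[C@H]2[C@]3(C)CC[C@@H](OC(=S)SC)[C@](C)(COCc4ccccc4)[C@H]3CC[C@]2(C)O1
F10 | step 7 | (4S)-4-[2-(benzenesulfonyl)ethyl]-2,2,4-trimethyl-1,3-dioxolane | C[C@]1(CCS(=O)(=O)c2ccccc2)COC(C)(C)O1
F11 | step 7 | (4S)-4-[(4E,8E)-2-(benzenesulfonyl)-4,8-dimethyl-11-(2-methyl-1,3-dioxolan-2-yl)undeca-4,8-dien-1-yl]-2,2,4-trimethyl-1,3-dioxolane (both epimers at the sulfonyl carbon) | CC1(CC/C=C(\C)CC/C=C(\C)CC(C[C@@]2(C)COC(C)(C)O2)S(=O)(=O)c3ccccc3)OCCO1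
F12 | step 13 | (4S,5S,8S,9S,10R)-18-(benzyloxy)-8-[(trimethylsilyl)oxy]-14,15-dinorlabdan-13-one | CC(=O)CC[C@H]1[C@]2(C)CCC[C@](C)(COCc3ccccc3)[C@H]2CC[C@]1(C)O[Si](C)(C)C
F13 | step 13 | ethyl (4S,5S,8S,9S,10R,13E)-18-(benzyloxy)-8-[(trimethylsilyl)oxy]labd-13-en-15-oate | CCOC(=O)/C=C(\C)CC[C@H]1[C@]2(C)CCC[C@](C)(COCc3ccccc3)[C@H]2CC[C@]1(C)O[Si](C)(C)C
F14 | step 15 | ethyl (4S,5S,8S,9S,10R,13S)-18-(benzyloxy)-8-hydroxylabdan-15-oate | C[C@H](CC(=O)OCC)CC[C@H]1[C@]2(C)CCC[C@](C)(COCc3ccccc3)[C@H]2CC[C@]1(C)O
A1 | alternative 1 | 4-[(tert-butyldimethylsilyl)oxy]-4-methylcyclohexa-2,5-dien-1-one | CC1(O[Si](C)(C)C(C)(C)C)C=CC(=O)C=C1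
A2 | alternative 1 | bis[(3R)-5-(benzyloxy)-3-methylpentyl]zinc (spatial arrangement at C13 as in 24) | C[C@H](CCOCc1ccccc1)CC[Zn]CC[C@H](C)CCOCc1ccccc1
A3 | alternative 1 | (4S,5S,6S)-5-[(3S)-5-(benzyloxy)-3-methylpentyl]-4-[(tert-butyldimethylsilyl)oxy]-4,6-dimethylcyclohex-2-en-1-one | C[C@H](CCOCc1ccccc1)CC[C@H]1[C@H](C)C(=O)C=C[C@]1(C)O[Si](C)(C)C(C)(C)C
A4 | alternative 2 | (2E,7S,8E,10E)-11-[(tert-butyldimethylsilyl)oxy]-3,7-dimethyl-7-{[(triisopropylsilyl)oxy]methyl}undeca-2,8,10-trienal | O=C/C=C(\C)CCC[C@](C)(CO[Si](C(C)C)(C(C)C)C(C)C)/C=C/C=C/O[Si](C)(C)C(C)(C)C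
A5 | alternative 2 | (1S,2R,4aS,5S,8aR)-2-[(tert-butyldimethylsilyl)oxy]-5,8a-dimethyl-5-{[(triisopropylsilyl)oxy]methyl}-1,2,4a,5,6,7,8,8a-octahydronaphthalene-1-carbaldehyde | O=C[C@H]1[C@]2(C)CCC[C@](C)(CO[Si](C(C)C)(C(C)C)C(C)C)[C@H]2C=C[C@H]1O[Si](C)(C)C(C)(C)C
A6 | alternative 3 | 3-(2-{(2S,3S)-3-[(3S)-5-[(tert-butyldimethylsilyl)oxy]-3-methylpentyl]-2-methyloxiran-2-yl}ethyl)-2,4-dimethylphenol | Cc1ccc(O)c(C)c1CC[C@]2(C)O[C@H]2CC[C@H](C)CCO[Si](C)(C)C(C)(C)C
A7 | alternative 3 | (4aS,5S,6S)-5-[(3S)-5-[(tert-butyldimethylsilyl)oxy]-3-methylpentyl]-6-hydroxy-1,4a,6-trimethyl-5,6,7,8-tetrahydronaphthalen-2(4aH)-one | C[C@H](CCO[Si](C)(C)C(C)(C)C)CC[C@H]1[C@]2(C)C=CC(=O)C(C)=C2CC[C@]1(C)O
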